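**Retrosynthetic overview**

1. Ring B (the dihydropyran) is made last, in a three-component Knoevenagel/oxa-(4+2) cascade of diformylphloroglucinol 14, benzaldehyde 15 and diene 12. The aryl–CHPh and CHPh–CH2 bonds form first, and the O–C(spiro) bond closes the ring.
2. Enabling feature: the spiro carbon (C-4, cadinane numbering) is the tertiary, allylic carbon of cyclohexene ring C, next to C-5=C-6. In 12 it is the inner carbon of an exocyclic methylene (C-4=C-15) held s-trans to C-5=C-6, so attack at C-15 gives an allyl cation that the phenol oxygen closes at C-4 (six-membered ring B).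
3. Diene 12 comes from enone 11 (Wittig), and 11 from cis-decalone 9 (thermodynamic enol silane, then Saegusa–Ito). The C-10 methyl comes from a ketone by methylenation and hydrogenation.
4. Ring C comes from a Diels–Alder reaction of (S)-cryptone 5 with silyloxydiene 2 anti to isopropyl (sets C-1). Ring D comes from an organocatalytic Michael addition and aldol condensation (sets C-7).
5. Order of ring formation: D (step 3), C (step 4), aromatic ring A used intact (formylated in step 9), B (step 10).

Key step: step 10

Remark: cadinane numbers are used for the terpene carbons (C-1/C-6 ring fusion, C-4 spiro carbon, C-7 isopropyl-bearing, C-10 methyl-bearing, C-15 the pyran CH2, C-1' the benzylic carbon). The silyloxydiene 2 and the dialdehyde 14 are assumed to be prepared rather than bought, and the enantiomeric purity of the series is that of step 2.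

**Route**

Step 1
Reactants: 1 but-3-en-2-one
Product: 2 2-{[tert-butyl(dimethyl)silyl]oxy}buta-1,3-diene
Conditions: tBuMe2SiOTf, Et3N, Et2O, 0 °C
Reagents that add atoms: tert-butyldimethylsilyl trifluoromethanesulfonate, CC(C)(C)[Si](C)(C)OS(=O)(=O)C(F)(F)F
Why: Soft enolisation of the enone and O-silylation of the cross-conjugated enolate (silyl enol ether formation) is the standard access to 2-silyloxybutadienes; no stereocentre is formed.

Step 2
Reactants: 3 3-methylbutanal; 1 but-3-en-2-one
Product: 4 (2S)-5-oxo-2-(propan-2-yl)hexanal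
Conditions: (S)-2-[methoxy(diphenyl)methyl]pyrrolidine (5 mol%), ethyl 3,4-dihydroxybenzoate (20 mol%), neat, 4 °C
Reagents that add atoms: none
Why: Enamine-catalysed asymmetric Michael addition, in which the (E)-enamine of 3 is shielded on one face by the methoxydiphenylmethyl group and should attack the vinyl ketone with its open face to set the (S) centre that becomes C-7.

Step 3
Reactants: 4 (2S)-5-oxo-2-(propan-2-yl)hexanal
Product: 5 (4S)-4-(propan-2-yl)cyclohex-2-en-1-one
Conditions: LiOH, iPrOH, 25 °C
Reagents that add atoms: none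
Why: Intramolecular aldol condensation of the methyl ketone onto the aldehyde and dehydration close ring D under mild base, under which the α-branched stereocentre should be retained.

Step 4
Reactants: 5 (4S)-4-(propan-2-yl)cyclohex-2-en-1-one; 2 2-{[tert-butyl(dimethyl)silyl]oxy}buta-1,3-diene
Product: 6 (4S,4aS,8aS)-6-{[tert-butyl(dimethyl)silyl]oxy}-4-(propan-2-yl)-3,4,4a,5,8,8a-hexahydronaphthalen-1(2H)-one
Conditions: HNTf2 (10 mol%), CH2Cl2, −78 to −40 °C; Et3N quench
Reagents that add atoms: none
Why: Triflimide-catalysed (silylium-mediated) Diels–Alder reaction of a 2-silyloxydiene with a cyclohexenone, with "para" regiochemistry, addition to the enone face anti to the 4-isopropyl group and suprafacial delivery, should set C-1 and C-6 as a cis ring fusion with both hydrogens syn to isopropyl.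

Step 5
Reactants: 6 (4S,4aS,8aS)-6-{[tert-butyl(dimethyl)silyl]oxy}-4-(propan-2-yl)-3,4,4a,5,8,8a-hexahydronaphthalen-1(2H)-one
Product: 7 tert-butyl(dimethyl){[(4aS,8S,8aS)-5-methylidene-8-(propan-2-yl)-1,4,4a,5,6,7,8,8a-octahydronaphthalen-2-yl]oxy}silane
Conditions: Cp2TiMe2, toluene, 65 °C, dark
Reagents that add atoms: dimethyltitanocene, C[Ti](C)(C1C=CC=C1)C1C=CC=C1
Why: Petasis methylenation by the non-basic titanium methylidene converts the C-10 ketone into the exocyclic alkene without epimerising the adjacent ring-fusion centre C-1 and leaves the silyl enol ether untouched.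

Step 6
Reactants: 7 tert-butyl(dimethyl){[(4aS,8S,8aS)-5-methylidene-8-(propan-2-yl)-1,4,4a,5,6,7,8,8a-octahydronaphthalen-2-yl]oxy}silane
Product: 9 (4aR,5R,8S,8aS)-5-methyl-8-(propan-2-yl)octahydronaphthalen-2(1H)-one, via silyl enol ether 8 (not isolated)
Conditions: H2 (4 atm), RhCl(PPh3)3 (5 mol%), toluene, 25 °C; then 1 M HCl, THF, 0 to 25 °C
Reagents that add atoms: none
Why: Homogeneous rhodium-catalysed hydrogenation should reduce only the 1,1-disubstituted alkene and add hydrogen to the face opposite the axial C-1–C-2 bond (the convex face of the cis-decalin, whose ring D chair carries isopropyl equatorial), which sets C-10 (R) with methyl cis to C-2, and mild acid then hydrolyses the silyl enol ether.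

Step 7
Reactants: 9 (4aR,5R,8S,8aS)-5-methyl-8-(propan-2-yl)octahydronaphthalen-2(1H)-one
Product: 11 (4aR,5R,8S)-5-methyl-8-(propan-2-yl)-4,4a,5,6,7,8-hexahydronaphthalen-2(3H)-one, via trimethylsilyl enol ether 10 (not isolated)
Conditions: Me3SiCl, NaI, Et3N, MeCN, 25 °C; pentane extraction; then Pd(OAc)2 (1.1 equiv), MeCN, 25 °C
Reagents that add atoms: none
Why: Thermodynamic enol silylation of a cis-fused 2-decalone should favour the enol ether towards the ring-fusion side (C-4=C-5, which flattens rather than over-puckers the shared bond, as in 5β-3-keto steroids that enolise towards C-4), and Saegusa–Ito oxidation then removes H-6 by β-hydride elimination to give the C-5=C-6 enone without touching C-1, C-7 or C-10.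

Step 8
Reactants: 11 (4aR,5R,8S)-5-methyl-8-(propan-2-yl)-4,4a,5,6,7,8-hexahydronaphthalen-2(3H)-one
Product: 12 (1S,4R,4aR)-4-methyl-7-methylidene-1-(propan-2-yl)-1,2,3,4,4a,5,6,7-octahydronaphthalene
Conditions: Ph3PCH3Br, KOtBu, THF, 0 °C
Reagents that add atoms: methyltriphenylphosphonium bromide, C[P+](c1ccccc1)(c1ccccc1)c1ccccc1.[Br-]
Why: Wittig methylenation of the enone carbonyl is 1,2-selective and gives the exocyclic/endocyclic s-trans diene, and the short reaction at low temperature should avoid γ-epimerisation at C-1 and C-7.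

Step 9
Reactants: 13 benzene-1,3,5-triol
Product: 14 2,4,6-trihydroxybenzene-1,3-dicarbaldehyde
Conditions: POCl3 (2.2 equiv), DMF (2.2 equiv), EtOAc, 0 to 25 °C; then H2O, 25 °C
Reagents that add atoms: N,N-dimethylformamide, CN(C)C=O; water, O
Why: Vilsmeier–Haack formylation of the strongly activated ring stops at the dialdehyde by stoichiometry, since each formyl group deactivates the ring, and hydrolysis of the bis-iminium salt releases the aldehydes.

Step 10
Reactants: 12 (1S,4R,4aR)-4-methyl-7-methylidene-1-(propan-2-yl)-1,2,3,4,4a,5,6,7-octahydronaphthalene; 14 2,4,6-trihydroxybenzene-1,3-dicarbaldehyde; 15 benzaldehyde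
Product: 17 guajadial C (spiro chroman; 4S 1'R 1R 7S 10R in cadinane numbering), via o-quinone methide 16 (not isolated)
Conditions: ethylenediammonium diacetate (20 mol%), 14 (1.2 equiv), 15 (2 equiv), 1,4-dioxane, 80 °C, argon
Reagents that add atoms: none
Why: Iminium-catalysed Knoevenagel condensation of benzaldehyde at the only free ring carbon of 14 and loss of water give the (E)-o-quinone methide 16, whose benzylidene carbon is attacked by the terminal CH2 (C-15) of 12 in a polar, strongly asynchronous inverse-electron-demand oxa-(4+2) cycloaddition that is completed when the dienone oxygen bonds to C-4 of the developing C-4–C-5–C-6 allyl cation. The closest known reaction type is the three-component o-quinone methide hetero-Diels–Alder reaction of diformylphloroglucinol, an aldehyde and a terpene with an exocyclic methylene or trisubstituted alkene, which gives spiro and fused chromans. Ring B closes in the (4+2) mode, in the stepwise limit as a 6-exo-trig attack of the phenoxide oxygen on the allyl cation terminus. The spiro centre C-4 (S) should be set by approach to the diene face opposite the axial C-7 isopropyl group (ring D of 12 must hold isopropyl and methyl axial because C-6 is sp2 and C-2 has to be equatorial), and C-1' (R) by the endo placement of the C-5=C-6 unit under the heterodiene of the (E)-quinone methide, which puts phenyl cis to C-5. The step needs site selectivity for C-4=C-15 over C-5=C-6, oxygen closure at C-4 and not C-6, and face and endo selectivity; these are secured by the more nucleophilic and accessible terminal CH2, the s-trans lock that keeps the diene from acting as a 4π partner, six- against eight-membered closure and the axial isopropyl shield, and minor diastereomers would be removed by chromatography.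

**Compound list**

1 | but-3-en-2-one (methyl vinyl ketone) | CC(=O)C=C | starting material
2 | 2-{[tert-butyl(dimethyl)silyl]oxy}buta-1,3-diene | C=CC(=C)O[Si](C)(C)C(C)(C)C | intermediate
3 | 3-methylbutanal | CC(C)CC=O | starting material
4 | (2S)-5-oxo-2-(propan-2-yl)hexanal | CC(C)[C@@H](C=O)CCC(C)=O | intermediate
5 | (4S)-4-(propan-2-yl)cyclohex-2-en-1-one ((S)-cryptone) | CC(C)[C@@H]1CCC(=O)C=C1 | intermediate
6 | (4S,4aS,8aS)-6-{[tert-butyl(dimethyl)silyl]oxy}-4-(propan-2-yl)-3,4,4a,5,8,8a-hexahydronaphthalen-1(2H)-one (cis-fused) | CC(C)[C@@H]1CCC(=O)[C@H]2CC=C(O[Si](C)(C)C(C)(C)C)C[C@@H]12 | intermediate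
7 | tert-butyl(dimethyl){[(4aS,8S,8aS)-5-methylidene-8-(propan-2-yl)-1,4,4a,5,6,7,8,8a-octahydronaphthalen-2-yl]oxy}silane | CC(C)[C@@H]1CCC(=C)[C@H]2CC=C(O[Si](C)(C)C(C)(C)C)C[C@@H]12 | intermediate
8 | tert-butyl(dimethyl){[(4aR,5R,8S,8aS)-5-methyl-8-(propan-2-yl)-1,4,4a,5,6,7,8,8a-octahydronaphthalen-2-yl]oxy}silane | CC(C)[C@@H]1CC[C@@H](C)[C@H]2CC=C(O[Si](C)(C)C(C)(C)C)C[C@@H]12 | intermediate
9 | (4aR,5R,8S,8aS)-5-methyl-8-(propan-2-yl)octahydronaphthalen-2(1H)-one (cis-fused) | CC(C)[C@@H]1CC[C@@H](C)[C@H]2CCC(=O)C[C@@H]12 | intermediate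
10 | trimethyl{[(4aR,5R,8S,8aS)-5-methyl-8-(propan-2-yl)-3,4,4a,5,6,7,8,8a-octahydronaphthalen-2-yl]oxy}silane | CC(C)[C@@H]1CC[C@@H](C)[C@H]2CCC(O[Si](C)(C)C)=C[C@@H]12 | intermediate
11 | (4aR,5R,8S)-5-methyl-8-(propan-2-yl)-4,4a,5,6,7,8-hexahydronaphthalen-2(3H)-one | CC(C)[C@@H]1CC[C@@H](C)[C@H]2CCC(=O)C=C12 | intermediate
12 | (1S,4R,4aR)-4-methyl-7-methylidene-1-(propan-2-yl)-1,2,3,4,4a,5,6,7-octahydronaphthalene (trans-muurola-4(15),5-diene) | CC(C)[C@@H]1CC[C@@H](C)[C@H]2CCC(=C)C=C12 | intermediate
13 | benzene-1,3,5-triol (phloroglucinol) | Oc1cc(O)cc(O)c1 | starting material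
14 | 2,4,6-trihydroxybenzene-1,3-dicarbaldehyde (diformylphloroglucinol) | O=Cc1c(O)cc(O)c(C=O)c1O | intermediate
15 | benzaldehyde | O=Cc1ccccc1 | starting material
16 | (5E)-5-benzylidene-2,4-dihydroxy-6-oxocyclohexa-1,3-diene-1,3-dicarbaldehyde (o-quinone methide) | O=C1/C(=C/c2ccccc2)C(O)=C(C=O)C(O)=C1C=O | intermediate
17 | guajadial C: (2S,4R)-5,7-dihydroxy-4-phenylchromane-6,8-dicarbaldehyde spiro-linked at C-2 to C-2' of a (4a'R,5'R,8'S)-5'-methyl-8'-(propan-2-yl)-octahydronaphthalene with a C-1'=C-8a' double bond | CC(C)[C@@H]1CC[C@@H](C)[C@H]2CC[C@@]3(C=C12)C[C@H](c1ccccc1)c1c(O)c(C=O)c(O)c(C=O)c1O3 | target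

**Step count and risks**

Total step count: 10. Longest linear sequence: 8 steps (steps 2, 3, 4, 5, 6, 7, 8 and 10).

Steps most likely to fail:

Step 10. The acid- and heat-sensitive s-trans diene may isomerise into the ring, or the quinone methide may oligomerise or be hydrated faster than it is intercepted while it is generated under condensation conditions. In addition, the two faces of the diene may be discriminated less well than argued. The fallback separates generation of the quinone methide from the condensation. It sets out from 14, which is condensed with 15 and morpholine in ethanol at 25 °C (Betti three-component reaction) to give racemic 2,4,6-trihydroxy-5-[morpholin-4-yl(phenyl)methyl]benzene-1,3-dicarbaldehyde F1. F1 is isolated and then heated with 12 in toluene at 100 °C without any additive. Thermal extrusion of morpholine releases the quinone methide slowly and at low stationary concentration, so the route comes back at 16 and, in the same flask, at 17.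

Step 7. Enolisation of 9 towards C-3 instead of C-5 would place the double bond on the wrong side of the ketone. The fallback uses the regiochemistry that the cycloaddition of step 4 fixes. It sets out from 8, which for this purpose is isolated after the hydrogenation of step 6 and before the acid treatment. Oxidation of 8 with Pd(OAc)2 in MeCN/DMSO gives (4aS,5R,8S,8aS)-5-methyl-8-(propan-2-yl)-4a,5,6,7,8,8a-hexahydronaphthalen-2(1H)-one F2. Its only enolisable α position is C-5, so LiN(iPr)2 in THF at −78 °C followed by PhSeCl gives (4aS,5R,8S,8aS)-5-methyl-1-(phenylselanyl)-8-(propan-2-yl)-4a,5,6,7,8,8a-hexahydronaphthalen-2(1H)-one F3. Conjugate reduction of the disubstituted enone double bond with [(Ph3P)CuH]6 in wet benzene gives (4aR,5R,8S,8aS)-5-methyl-1-(phenylselanyl)-8-(propan-2-yl)octahydronaphthalen-2(1H)-one F4. Oxidation with H2O2 and pyridine in CH2Cl2 at 0 °C gives the selenoxide (4aR,5R,8S,8aS)-1-(benzeneseleninyl)-5-methyl-8-(propan-2-yl)octahydronaphthalen-2(1H)-one F5, which is not isolated; its syn elimination can only use H-6, and the route comes back at 11. The reduction has to precede the oxidation, because a cross-conjugated dienone with hydrogen at C-1 would tautomerise to a phenol.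

Step 6. The metal hydride may move the exocyclic double bond into the ring before it is reduced, which would erase C-1, or hydrogen may be delivered to the concave face and give the C-10 epimer. The fallback replaces syn delivery from a metal by a radical reduction under product-stability control. It sets out from 7, which is hydrolysed with 1 M HCl in THF at 0 °C to (4aS,8S,8aS)-5-methylidene-8-(propan-2-yl)octahydronaphthalen-2(1H)-one F6. Hydrogen-atom-transfer hydrogenation of F6 (Mn(dpm)3 with dpm = 2,2,6,6-tetramethylheptane-3,5-dionate, PhSiH3, tBuOOH, iPrOH, 25 °C) passes through the tertiary C-10 radical, which should take up hydrogen so that the methyl group ends equatorial, and the route comes back at 9.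

Further compounds
F1 | step 10 | 2,4,6-trihydroxy-5-[morpholin-4-yl(phenyl)methyl]benzene-1,3-dicarbaldehyde (racemic) | O=Cc1c(O)c(C=O)c(O)c(C(c2ccccc2)N2CCOCC2)c1O
F2 | step 7 | (4aS,5R,8S,8aS)-5-methyl-8-(propan-2-yl)-4a,5,6,7,8,8a-hexahydronaphthalen-2(1H)-one | CC(C)[C@@H]1CC[C@@H](C)[C@H]2C=CC(=O)C[C@@H]12
F3 | step 7 | (4aS,5R,8S,8aS)-5-methyl-1-(phenylselanyl)-8-(propan-2-yl)-4a,5,6,7,8,8a-hexahydronaphthalen-2(1H)-one (epimers at C-1) | CC(C)[C@@H]1CC[C@@H](C)[C@H]2C=CC(=O)C([Se]c3ccccc3)[C@@H]12
F4 | step 7 | (4aR,5R,8S,8aS)-5-methyl-1-(phenylselanyl)-8-(propan-2-yl)octahydronaphthalen-2(1H)-one (epimers at C-1) | CC(C)[C@@H]1CC[C@@H](C)[C@H]2CCC(=O)C([Se]c3ccccc3)[C@@H]12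
F5 | step 7 | (4aR,5R,8S,8aS)-1-(benzeneseleninyl)-5-methyl-8-(propan-2-yl)octahydronaphthalen-2(1H)-one (not isolated) | CC(C)[C@@H]1CC[C@@H](C)[C@H]2CCC(=O)C([Se](=O)c3ccccc3)[C@@H]12
F6 | step 6 | (4aS,8S,8aS)-5-methylidene-8-(propan-2-yl)octahydronaphthalen-2(1H)-one | CC(C)[C@@H]1CCC(=C)[C@H]2CCC(=O)C[C@@H]12
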